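## The problem

16-Oxosarcoglaucol acetate (27) is a cembranoid in which a 14-membered carbocycle is bridged by an α-methyl butenolide. The ring is numbered C1 (butenolide β-carbon), C2 (lactone O–CH), C3=C4(Me), C5, C6, C7=C8(CO2Me), C9, C10, C11=C12(Me), C13(OAc) and C14; C15 and C16 are the butenolide α-carbon and carbonyl. Three trisubstituted ring alkenes need defined geometry: C3=C4 (E), C7=C8 (ester cis to C6, Z by the sequence rules) and C11=C12 (E). The tetrasubstituted C1=C15 alkene is shared by lactone and macrocycle and cannot be made by a simple olefination. There are only two stereocentres, C2 (S) and C13 (S), and they face each other across the flat butenolide, so neither can be relied on to control the other. C2 is fragile: its hydrogen is a butenolide γ-proton that is also allylic to C3=C4 (base leads to a furanolate and racemisation), and its C–O bond is doubly allylic (acid leads to ionisation). The C13 allylic acetate, the methyl ester and the enolisable C14 methylene next to any C13 carbonyl rule out strong bases, hydrides and hard nucleophiles late in the route. The enabling feature is the substitution pattern O–C2, C14–C1 and C16–C15 with the carboxyl carbon cis to the C2 oxygen. This is exactly what anti addition of a carbon nucleophile and CO2 across the alkyne of a 1-propynyl carbinol produces.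

## Retrosynthesis

**Acetate and silyl ether.** Target 27 is traced back to allylic alcohol 26 and then to triethylsilyl ether 25 by cutting only O–acyl and O–Si bonds. The acetate goes on last because it is the most labile group in the molecule. The forward steps must only keep C13 and C2 intact.

**C12–C13 ring bond.** Cutting C12–C13 in 25 gives the open-chain ynal 24, with the aldehyde at C13 and a methyl-capped alkyne at C11≡C12. A macrocyclic olefination at C7=C8 would have to fix the ester-cis geometry inside a forming ring. Cuts at C2–C3 or C13–C14 need carbanions beside the base-sensitive butenolide. Metathesis at a trisubstituted alkene gives no control of geometry. The chosen cut lets one reductive coupling form the ring, the 11E alkene and the C13–O bond from two stable functional groups. The forward reaction must bond the methyl-bearing alkyne carbon to the aldehyde, deliver hydrogen syn, and choose a face at C13; the last point is the open one.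

**C13 aldehyde.** The aldehyde of 24 is masked as the terminal alkene of allyl butenolide 22 (C13=CH2 in place of C13=O). With C14 flanked by the butenolide and the carbonyl, the aldehyde is too enolisable to carry, so it is released one step before ring closure. The forward cleavage must pick the monosubstituted alkene out of four alkenes and one alkyne.

**C7=C8.** Cutting this alkene in 22 gives aldehyde 17 and phosphonate 21. The phosphonate brings C8 to C12 with the ester carbon and the C12 methyl in one piece. An sp3–sp3 cut at C8–C9 or C9–C10 would leave the geometry unsolved, whereas a kinetic Still–Gennari olefination places the ester cis to C6. Phosphonate 21 comes from the commercial phosphonoacetate 20 and iodide 19, made from pent-3-yn-1-ol (18).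

**C7 oxidation level.** Aldehyde 17 comes from alcohol 16 and silyl ether 15, by deprotection and oxidation only.

**Butenolide (key disconnection).** In 15 the bonds C1–C14, C15–C16 and O–C16 are cut together, giving propargylic carbinol 10, allylmagnesium bromide (11) and CO2 (12). Building the lactone by olefination or metathesis would have to form a tetrasubstituted alkene. Attaching the C3 chain to a preformed butenolide would need γ-deprotonation at C2. The three-component cut derives the alkene geometry and the placement of C14 and C16 from the alkoxide chelate, and it leaves C2 as a simple secondary carbinol. The precursor has no ring and one stereocentre.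

**C2 stereocentre and C2–C3.** Carbinol 10 comes from ynenone 9 by asymmetric transfer hydrogenation, which sets C2 by reagent control. Ynenone 9 is cut at C2–C3 into alkenyl iodide 4 and Weinreb amide 6, the latter from but-2-ynoic acid (5). This joins two small pieces at the ketone oxidation level and avoids a separate oxidation.

**C3=C4.** Alkenyl iodide 4 comes from silyl ether 2 by methyl-alumination and iodination of the terminal alkyne, which forms the C4–methyl bond and the E geometry in one step. Silyl ether 2 is made from pent-4-yn-1-ol (1).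

## Roads not taken

**Alternative 1:** The cut is C1–C2 of the carbocycle, traced back by a retro-[2,3]-Wittig shift to the 17-membered propargyl allyl ether A1, in which oxygen links C2 and C17. In the forward step, lithiation at the propargylic carbon C2 of A1 gives a carbanion that attacks C1; O–C17 breaks and the ring contracts to the 14-membered propargylic alcohol A2.
- Merits: the large ether ring is easy to close, the sigmatropic step forms a ring C–C bond and the C2 carbinol together, and C13 is set before any ring exists. On that last point it is better than the chosen plan.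
- Weak points: the new stereocentre at C1 is wasted, because C1 is sp2 in the target. The sense at C2 must be induced from remote C13 or by a chiral base. The C17 methylene is also α to oxygen and allylic, so it competes for the base.
- Distance to target: A2 still needs a directed methyl addition across C3≡C4, release of two orthoesters, lactonisation, and migration of the exocyclic alkene into the ring.
- Comparison: the chosen plan sets against the secure C13 the fact that its key step delivers the butenolide complete, at the right oxidation level, in one operation from an acyclic carbinol.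

**Alternative 2:** The cut is C12–C13. In the forward step Ni(cod)2 with a small N-heterocyclic carbene and Et3SiH closes an ynal to the 13-O-triethylsilyl macrocycle A3.
- Merits: ring, 11E alkene and carbinol form in one step, from functional groups that survive the earlier chemistry.
- Weak points: no reagent control of the C13 face, and an enolisable aldehyde beside the butenolide.
- Comparison: this is the ring closure the chosen route itself uses in step 13; A3 is the same structure as 25. As a ring-forming method the two are equal, including the C13 weakness. As a headline strategy, Alternative 2 leaves open how the tetrasubstituted butenolide and C2 are made; the chosen plan answers this with the three-bond assembly of step 6.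

**Alternative 3:** The cut is the C11≡C12 triple bond of a cycloalkyne. In the forward step the diyne A4, which already carries the butenolide and the C13 silyl ether, undergoes ring-closing alkyne metathesis with a molybdenum alkylidyne such as Mo(≡CC6H4OMe)(OSiPh3)3. 2-Butyne is lost and cycloalkyne A5 forms. After desilylation, hydroxyl-directed trans-hydrostannation ([Cp*RuCl]4, Bu3SnH) and methyl-for-tin exchange would install the C12 methyl with E geometry.
- Merits: C13 is fixed before ring closure by reagent-controlled propynylation of the same C13 aldehyde, alkyne metathesis ignores all the alkenes, and the trans-addition gives the E ring alkene. In control of C13 this road is better than the chosen plan.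
- Weak points: three further operations after ring closure against one, a stoichiometric tin reagent near the end, and a Lewis-acidic alkylidyne in the presence of the lactone and the doubly allylic C2–O bond.
- Comparison: the chosen plan sets against it the shorter endgame and the use of both C13 epimers by inversion. The butenolide assembly of step 6 could feed this ring closure equally well, so it is the natural reserve if the C13 problem proves intractable.

Key step: step 6

Remark on the chemistry: the facial sense of the transfer hydrogenation in step 5 is assigned by analogy with alkyl alkynyl ketones, the alkynyl group taking the position next to the arene ligand.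

Remark on the chemistry: the ring closure in step 13 is assumed to give the (13S) silyl ether as a separable component of an epimer pair; the (13R) epimer is converted into the target by inversion, as described after the route.

## Route

Step 1
Reactants: 1 pent-4-yn-1-ol
Product: 2 tert-butyl(dimethyl)(pent-4-yn-1-yloxy)silane
Conditions: TBSCl, imidazole, CH2Cl2, 0 °C to rt
Reagents that add atoms: tert-butyldimethylsilyl chloride, CC(C)(C)[Si](C)(C)Cl
Why: Imidazole-assisted silylation of a primary alcohol; the terminal alkyne is untouched.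

Step 2
Reactants: 2 tert-butyl(dimethyl)(pent-4-yn-1-yloxy)silane
Product: 4 tert-butyl{[(4E)-5-iodo-4-methylpent-4-en-1-yl]oxy}dimethylsilane, via alkenyl(dimethyl)alane 3 (not isolated)
Conditions: AlMe3 (2 equiv), Cp2ZrCl2 (25 mol%), CH2Cl2, 0 °C to rt; then I2, THF, −30 to 0 °C
Reagents that add atoms: trimethylaluminium, C[Al](C)C; iodine, II
Why: Negishi carboalumination adds methyl and aluminium syn across the terminal alkyne with methyl on the internal carbon, and iodinolysis of the C–Al bond of 3 proceeds with retention, which fixes the E geometry of the later C3=C4 alkene; the silyl ether is tolerated.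

Step 3
Reactants: 5 but-2-ynoic acid
Product: 6 N-methoxy-N-methylbut-2-ynamide
Conditions: MeNH(OMe)·HCl, EDC·HCl, N-methylmorpholine, CH2Cl2, 0 °C to rt
Reagents that add atoms: N,O-dimethylhydroxylamine hydrochloride, CNOC.Cl
Why: Carbodiimide amide coupling to the Weinreb amide; the weakly basic alkoxyamine acylates faster than it adds to the triple bond.

Step 4
Reactants: 4 tert-butyl{[(4E)-5-iodo-4-methylpent-4-en-1-yl]oxy}dimethylsilane; 6 N-methoxy-N-methylbut-2-ynamide
Product: 9 (5E)-9-{[tert-butyl(dimethyl)silyl]oxy}-6-methylnon-5-en-2-yn-4-one, via alkenyllithium 7 (not isolated), via lithium hemiaminal alkoxide 8 (not isolated)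
Conditions: t-BuLi (2.1 equiv), Et2O, −78 °C; then 6, −78 °C; cold aq. NH4Cl quench
Reagents that add atoms: none
Why: Iodine–lithium exchange retains alkene geometry, and Weinreb ketone synthesis stops at the ketone because chelate 8 survives until the cold quench; this forms the C2–C3 bond at the ketone oxidation level.

Step 5
Reactants: 9 (5E)-9-{[tert-butyl(dimethyl)silyl]oxy}-6-methylnon-5-en-2-yn-4-one
Product: 10 (4S,5E)-9-{[tert-butyl(dimethyl)silyl]oxy}-6-methylnon-5-en-2-yn-4-ol
Conditions: Ru[(S,S)-TsDPEN](p-cymene) (2 mol%), i-PrOH, rt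
Reagents that add atoms: none
Why: Noyori asymmetric transfer hydrogenation of an alkynyl ketone: hydride and proton pass to C=O in the outer sphere with the alkynyl group beside the arene ligand, so the (S,S) catalyst should set C2 as S; the base-free conditions spare the ynone, and C=C and C≡C are not reduced.

Step 6
Reactants: 10 (4S,5E)-9-{[tert-butyl(dimethyl)silyl]oxy}-6-methylnon-5-en-2-yn-4-ol; 11 allylmagnesium bromide; 12 carbon dioxide
Product: 15 (5S)-5-[(1E)-5-{[tert-butyl(dimethyl)silyl]oxy}-2-methylpent-1-en-1-yl]-3-methyl-4-(prop-2-en-1-yl)furan-2(5H)-one, via alkenylmagnesium chelate 13 (not isolated), via hydroxy acid 14 (not isolated)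
Conditions: 11 (3.5 equiv), CuI (10 mol%), Et2O, −20 °C to rt; then CO2 (1 atm), −20 °C to rt; then 1 M aq. HCl, 0 °C
Reagents that add atoms: none
Why: The first equivalent of 11 deprotonates 10 (propene is lost), and the magnesium alkoxide directs a CuI-catalysed allyl transfer to the proximal alkyne carbon C1 while magnesium ends on C15 trans to the allyl group, giving the five-membered chelate 13. CO2 inserts into the C15–Mg bond with retention of alkene geometry, and acidification frees hydroxy acid 14, whose carboxyl and hydroxyl groups are cis. Acid 14 closes the butenolide by 5-exo-trig acyl substitution (O–C16). The closest known reaction type is the copper-catalysed anti-carbomagnesiation of propargylic alcohols with carboxylative trapping of the chelated alkenylmagnesium. No stereocentre is formed, and the C2–O bond is never broken, so the S configuration of 10 is carried into 15. The step needs regiocontrol (allyl to C1, carboxyl to C15) and anti addition, both secured by the alkoxide chelate. It also needs chemoselectivity, which follows because the trisubstituted alkene and the silyl ether are inert to the Grignard reagent. The acid treatment is kept cold and short because C2–O is doubly allylic.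

Step 7
Reactants: 15 (5S)-5-[(1E)-5-{[tert-butyl(dimethyl)silyl]oxy}-2-methylpent-1-en-1-yl]-3-methyl-4-(prop-2-en-1-yl)furan-2(5H)-one
Product: 16 (5S)-5-[(1E)-5-hydroxy-2-methylpent-1-en-1-yl]-3-methyl-4-(prop-2-en-1-yl)furan-2(5H)-one
Conditions: HF·pyridine, pyridine, THF, 0 °C to rt
Reagents that add atoms: none
Why: Buffered fluoride cleavage of a primary silyl ether; a non-basic fluoride source is used because C2–H is a butenolide γ-proton.

Step 8
Reactants: 16 (5S)-5-[(1E)-5-hydroxy-2-methylpent-1-en-1-yl]-3-methyl-4-(prop-2-en-1-yl)furan-2(5H)-one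
Product: 17 (4E)-4-methyl-5-[(2S)-4-methyl-5-oxo-3-(prop-2-en-1-yl)-2,5-dihydrofuran-2-yl]pent-4-enal
Conditions: Dess–Martin periodinane, NaHCO3, CH2Cl2, 0 °C to rt
Reagents that add atoms: none
Why: Dess–Martin oxidation of a primary alcohol under buffered neutral conditions, with no over-oxidation and no base that could epimerise C2.

Step 9
Reactants: 18 pent-3-yn-1-ol
Product: 19 5-iodopent-2-yne
Conditions: I2, PPh3, imidazole, CH2Cl2, 0 °C
Reagents that add atoms: iodine, II
Why: Appel-type iodination of a primary alcohol by SN2 displacement of the oxyphosphonium group.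

Step 10
Reactants: 20 methyl [bis(2,2,2-trifluoroethoxy)phosphoryl]acetate; 19 5-iodopent-2-yne
Product: 21 methyl 2-[bis(2,2,2-trifluoroethoxy)phosphoryl]hept-5-ynoate (racemic)
Conditions: NaH, DMF, 0 °C to rt (20 in excess)
Reagents that add atoms: none
Why: SN2 C-alkylation of the sodium phosphonoacetate with a primary iodide; the excess of 20 limits dialkylation, and the racemic α-centre is destroyed in step 11.

Step 11
Reactants: 17 (4E)-4-methyl-5-[(2S)-4-methyl-5-oxo-3-(prop-2-en-1-yl)-2,5-dihydrofuran-2-yl]pent-4-enal; 21 methyl 2-[bis(2,2,2-trifluoroethoxy)phosphoryl]hept-5-ynoate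
Product: 22 methyl (2Z,6E)-6-methyl-7-[(2S)-4-methyl-5-oxo-3-(prop-2-en-1-yl)-2,5-dihydrofuran-2-yl]-2-(pent-3-yn-1-yl)hepta-2,6-dienoate
Conditions: 21, KN(SiMe3)2, 18-crown-6, THF, −78 °C; then 17, −78 °C
Reagents that add atoms: none
Why: Still–Gennari olefination: the electron-poor phosphonate with a dissociated potassium counter-ion eliminates rapidly from the kinetic adduct and places the ester cis to C6 (2Z); the anion is preformed so that no free amide base meets the butenolide.

Step 12
Reactants: 22 methyl (2Z,6E)-6-methyl-7-[(2S)-4-methyl-5-oxo-3-(prop-2-en-1-yl)-2,5-dihydrofuran-2-yl]-2-(pent-3-yn-1-yl)hepta-2,6-dienoate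
Product: 24 methyl (2Z,6E)-6-methyl-7-[(2S)-4-methyl-5-oxo-3-(2-oxoethyl)-2,5-dihydrofuran-2-yl]-2-(pent-3-yn-1-yl)hepta-2,6-dienoate, via terminal diol 23 (not isolated)
Conditions: OsO4 (2 mol%), NMO (1.1 equiv), acetone/H2O, 0 °C; then NaIO4, 0 °C to rt
Reagents that add atoms: N-methylmorpholine N-oxide, C[N+]1([O-])CCOCC1 (terminal source of the aldehyde oxygen, passed on by OsO4, O=[Os](=O)(=O)=O)
Why: Two-stage Lemieux–Johnson cleavage: the allyl alkene is the least hindered and the only one that is neither conjugated to a carbonyl nor deactivated by an allylic acyloxy group, as C3=C4 is by the lactone oxygen, and OsO4 leaves the alkyne alone; the diol centre of 23 is lost on cleavage.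

Step 13
Reactants: 24 methyl (2Z,6E)-6-methyl-7-[(2S)-4-methyl-5-oxo-3-(2-oxoethyl)-2,5-dihydrofuran-2-yl]-2-(pent-3-yn-1-yl)hepta-2,6-dienoate
Product: 25 (2S,13S)-13-O-triethylsilyl-16-oxosarcoglaucol (macrocyclic silyl ether)
Conditions: Ni(cod)2 (30 mol%), IMes (free carbene, 30 mol%), Et3SiH (5 equiv), THF, 2 mM, slow addition of 24, rt
Reagents that add atoms: triethylsilane, CC[SiH](CC)CC
Why: Nickel-catalysed reductive alkyne–aldehyde coupling: zerovalent nickel–IMes joins alkyne and aldehyde to an oxanickelacycle with the methyl-bearing carbon C12 at the new bond (small carbene, endocyclic closure of the 14-membered ring), and σ-bond metathesis with Et3SiH then delivers hydrogen to C11 syn to C13 (11E) and silylates oxygen; C13 forms under substrate control from C2 only, so 25 is expected with its C13 epimer and is separated from it.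

Step 14
Reactants: 25 (2S,13S)-13-O-triethylsilyl-16-oxosarcoglaucol
Product: 26 (2S,13S)-16-oxosarcoglaucol (C13 alcohol)
Conditions: HF·pyridine, pyridine, THF, 0 °C
Reagents that add atoms: none
Why: Buffered fluoride cleavage of a secondary triethylsilyl ether without ionising the allylic C13–O bond or deprotonating C2.

Step 15
Reactants: 26 (2S,13S)-16-oxosarcoglaucol
Product: 27 16-oxosarcoglaucol acetate
Conditions: Ac2O, pyridine, DMAP (cat.), CH2Cl2, 0 °C
Reagents that add atoms: acetic anhydride, CC(=O)OC(C)=O
Why: DMAP-catalysed O-acylation of a secondary allylic alcohol with retention at C13; the mild base and low temperature leave C2–H alone.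

## Compound list

1 | pent-4-yn-1-ol | C#CCCCO | starting material
2 | tert-butyl(dimethyl)(pent-4-yn-1-yloxy)silane | C#CCCCO[Si](C)(C)C(C)(C)C | intermediate
3 | [(1E)-5-{[tert-butyl(dimethyl)silyl]oxy}-2-methylpent-1-en-1-yl]dimethylalane | C/C(=C\[Al](C)C)CCCO[Si](C)(C)C(C)(C)C | intermediate
4 | tert-butyl{[(4E)-5-iodo-4-methylpent-4-en-1-yl]oxy}dimethylsilane | C/C(=C\I)CCCO[Si](C)(C)C(C)(C)C | intermediate
5 | but-2-ynoic acid | CC#CC(=O)O | starting material
6 | N-methoxy-N-methylbut-2-ynamide | CC#CC(=O)N(C)OC | intermediate
7 | [(1E)-5-{[tert-butyl(dimethyl)silyl]oxy}-2-methylpent-1-en-1-yl]lithium | C/C(=C\[Li])CCCO[Si](C)(C)C(C)(C)C | intermediate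
8 | lithium (5E)-9-{[tert-butyl(dimethyl)silyl]oxy}-4-[methoxy(methyl)amino]-6-methylnon-5-en-2-yn-4-olate (carbinol centre racemic) | [Li+].CC#CC([O-])(N(C)OC)/C=C(C)/CCCO[Si](C)(C)C(C)(C)C | intermediate
9 | (5E)-9-{[tert-butyl(dimethyl)silyl]oxy}-6-methylnon-5-en-2-yn-4-one | CC#CC(=O)/C=C(C)/CCCO[Si](C)(C)C(C)(C)C | intermediate
10 | (4S,5E)-9-{[tert-butyl(dimethyl)silyl]oxy}-6-methylnon-5-en-2-yn-4-ol | CC#C[C@@H](O)/C=C(C)/CCCO[Si](C)(C)C(C)(C)C | intermediate
11 | allylmagnesium bromide | C=CC[Mg]Br | starting material
12 | carbon dioxide | O=C=O | starting material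
13 | (5S)-5-[(1E)-5-{[tert-butyl(dimethyl)silyl]oxy}-2-methylpent-1-en-1-yl]-3-methyl-4-(prop-2-en-1-yl)-2,5-dihydro-1,2-oxamagnesole (solvated chelate) | C=CCC1=C(C)[Mg]O[C@H]1/C=C(C)/CCCO[Si](C)(C)C(C)(C)C | intermediate
14 | (2Z)-3-[(1S,2E)-6-{[tert-butyl(dimethyl)silyl]oxy}-1-hydroxy-3-methylhex-2-en-1-yl]-2-methylhexa-2,5-dienoic acid | C=CC/C(=C(\C)C(=O)O)[C@@H](O)/C=C(C)/CCCO[Si](C)(C)C(C)(C)C | intermediate
15 | (5S)-5-[(1E)-5-{[tert-butyl(dimethyl)silyl]oxy}-2-methylpent-1-en-1-yl]-3-methyl-4-(prop-2-en-1-yl)furan-2(5H)-one | C=CCC1=C(C)C(=O)O[C@H]1/C=C(C)/CCCO[Si](C)(C)C(C)(C)C | intermediate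
16 | (5S)-5-[(1E)-5-hydroxy-2-methylpent-1-en-1-yl]-3-methyl-4-(prop-2-en-1-yl)furan-2(5H)-one | C=CCC1=C(C)C(=O)O[C@H]1/C=C(C)/CCCO | intermediate
17 | (4E)-4-methyl-5-[(2S)-4-methyl-5-oxo-3-(prop-2-en-1-yl)-2,5-dihydrofuran-2-yl]pent-4-enal | C=CCC1=C(C)C(=O)O[C@H]1/C=C(C)/CCC=O | intermediate
18 | pent-3-yn-1-ol | CC#CCCO | starting material
19 | 5-iodopent-2-yne | CC#CCCI | intermediate
20 | methyl [bis(2,2,2-trifluoroethoxy)phosphoryl]acetate | COC(=O)CP(=O)(OCC(F)(F)F)OCC(F)(F)F | starting material
21 | methyl 2-[bis(2,2,2-trifluoroethoxy)phosphoryl]hept-5-ynoate (racemic) | CC#CCCC(C(=O)OC)P(=O)(OCC(F)(F)F)OCC(F)(F)F | intermediate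
22 | methyl (2Z,6E)-6-methyl-7-[(2S)-4-methyl-5-oxo-3-(prop-2-en-1-yl)-2,5-dihydrofuran-2-yl]-2-(pent-3-yn-1-yl)hepta-2,6-dienoate | C=CCC1=C(C)C(=O)O[C@H]1/C=C(C)/CC/C=C(/CCC#CC)C(=O)OC | intermediate
23 | methyl (2Z,6E)-7-[(2S)-3-(2,3-dihydroxypropyl)-4-methyl-5-oxo-2,5-dihydrofuran-2-yl]-6-methyl-2-(pent-3-yn-1-yl)hepta-2,6-dienoate (diol centre undefined) | OCC(O)CC1=C(C)C(=O)O[C@H]1/C=C(C)/CC/C=C(/CCC#CC)C(=O)OC | intermediate
24 | methyl (2Z,6E)-6-methyl-7-[(2S)-4-methyl-5-oxo-3-(2-oxoethyl)-2,5-dihydrofuran-2-yl]-2-(pent-3-yn-1-yl)hepta-2,6-dienoate | O=CCC1=C(C)C(=O)O[C@H]1/C=C(C)/CC/C=C(/CCC#CC)C(=O)OC | intermediate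
25 | (2S,13S)-13-O-triethylsilyl-16-oxosarcoglaucol: 14-membered ring with 3E, 7Z and 11E alkenes, C1=C15 butenolide closed on the C2 oxygen, methyl ester on C8, OSiEt3 on C13 | COC(=O)/C1=C\CC/C(C)=C/[C@@H]2OC(=O)C(C)=C2C[C@H](O[Si](CC)(CC)CC)/C(C)=C/CC1 | intermediate
26 | (2S,13S)-16-oxosarcoglaucol (free C13 alcohol of the target) | COC(=O)/C1=C\CC/C(C)=C/[C@@H]2OC(=O)C(C)=C2C[C@H](O)/C(C)=C/CC1 | intermediate
27 | 16-oxosarcoglaucol acetate | COC(=O)/C1=C\CC/C(C)=C/[C@@H]2OC(=O)C(C)=C2C[C@H](OC(C)=O)/C(C)=C/CC1 | target

## Step count and risks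

Total step count: 15. Longest linear sequence: 12 steps (steps 1, 2, 4, 5, 6, 7, 8, 11, 12, 13, 14, 15).

**Step 6 (key step).**
- Risk: incomplete carboxylation of the tetrasubstituted, chelated alkenylmagnesium 13, which would then be protonated on work-up. The C15–Mg bond is flanked by a methyl group and the chelate ring, and addition to a methyl-capped alkyne is already slower than to a terminal one.
- Fallback: from 10 the same carbomagnesiation is quenched with iodine, a faster electrophile, to give (2Z,4S,5E)-9-{[tert-butyl(dimethyl)silyl]oxy}-2-iodo-6-methyl-3-(prop-2-en-1-yl)nona-2,5-dien-4-ol F1. Palladium-catalysed cyclocarbonylation of this (Z)-γ-iodoallylic alcohol (PdCl2(PPh3)2, CO at 1 atm, Et3N, THF) forms the same C15–C16 and O–C16 bonds and returns to the route at 15.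

**Step 13.**
- Risk: poor facial selectivity at C13. The only stereocentre, C2, sits four atoms away across a planar butenolide, so the aldehyde faces are hardly differentiated. The enolisable aldehyde is a secondary concern, addressed by the base-free carbene.
- Fallback: the epimer (2S,13R)-13-O-triethylsilyl-16-oxosarcoglaucol F2 is desilylated as in step 14 to (2S,13R)-16-oxosarcoglaucol F3. Mitsunobu esterification with acetic acid (PPh3, diisopropyl azodicarboxylate, toluene, 0 °C) inverts C13 and returns directly at 27. Both epimers of the ring closure then converge on the target.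

**Step 12.**
- Risk: insufficient chemoselectivity of the dihydroxylation, with C3=C4 attacked in competition. A trisubstituted alkene is intrinsically more electron-rich than a monosubstituted one, and only the allylic lactone oxygen and the branching at C2 hold it back.
- Fallback: from 15, cross-metathesis with 2-methyl-2-butene (second-generation Grubbs catalyst RuCl2(=CHPh)(PCy3)(H2IMes), CH2Cl2, 40 °C) touches only the terminal alkene. It gives (5S)-5-[(1E)-5-{[tert-butyl(dimethyl)silyl]oxy}-2-methylpent-1-en-1-yl]-3-methyl-4-(3-methylbut-2-en-1-yl)furan-2(5H)-one F4.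
- The operations of steps 7, 8 and 11 then lead through alcohol (5S)-5-[(1E)-5-hydroxy-2-methylpent-1-en-1-yl]-3-methyl-4-(3-methylbut-2-en-1-yl)furan-2(5H)-one F5 and aldehyde (4E)-4-methyl-5-[(2S)-4-methyl-3-(3-methylbut-2-en-1-yl)-5-oxo-2,5-dihydrofuran-2-yl]pent-4-enal F6 to enoate methyl (2Z,6E)-6-methyl-7-[(2S)-4-methyl-3-(3-methylbut-2-en-1-yl)-5-oxo-2,5-dihydrofuran-2-yl]-2-(pent-3-yn-1-yl)hepta-2,6-dienoate F7.
- The prenyl alkene of F7 is now the most electron-rich π bond. mCPBA (NaHCO3, CH2Cl2, 0 °C) should epoxidise it selectively to methyl (2Z,6E)-7-{(2S)-3-[(3,3-dimethyloxiran-2-yl)methyl]-4-methyl-5-oxo-2,5-dihydrofuran-2-yl}-6-methyl-2-(pent-3-yn-1-yl)hepta-2,6-dienoate F8. Cleavage with H5IO6 (THF/H2O, 0 °C) returns to the route at 24.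

**Step 5.**
- Risk: weak enantioface discrimination, because the ketone is flanked by two π groups (alkynyl and alkenyl) that can both sit beside the arene ligand.
- Fallback: from 4, the alkenyllithium 7 is formylated with DMF to (2E)-6-{[tert-butyl(dimethyl)silyl]oxy}-3-methylhex-2-enal F9. Catalytic asymmetric alkynylation with propyne (Me2Zn, ProPhenol ligand of the enantiomer that leads to the S carbinol, toluene, 0 °C) sets C2 by addition instead of reduction and returns at 10.

## Further compounds

F1 | step 6 | (2Z,4S,5E)-9-{[tert-butyl(dimethyl)silyl]oxy}-2-iodo-6-methyl-3-(prop-2-en-1-yl)nona-2,5-dien-4-ol | C=CC/C(=C(\C)I)[C@@H](O)/C=C(C)/CCCO[Si](C)(C)C(C)(C)C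
F2 | step 13 | (2S,13R)-13-O-triethylsilyl-16-oxosarcoglaucol | COC(=O)/C1=C\CC/C(C)=C/[C@@H]2OC(=O)C(C)=C2C[C@@H](O[Si](CC)(CC)CC)/C(C)=C/CC1
F3 | step 13 | (2S,13R)-16-oxosarcoglaucol | COC(=O)/C1=C\CC/C(C)=C/[C@@H]2OC(=O)C(C)=C2C[C@@H](O)/C(C)=C/CC1
F4 | step 12 | (5S)-5-[(1E)-5-{[tert-butyl(dimethyl)silyl]oxy}-2-methylpent-1-en-1-yl]-3-methyl-4-(3-methylbut-2-en-1-yl)furan-2(5H)-one | CC(C)=CCC1=C(C)C(=O)O[C@H]1/C=C(C)/CCCO[Si](C)(C)C(C)(C)C
F5 | step 12 | (5S)-5-[(1E)-5-hydroxy-2-methylpent-1-en-1-yl]-3-methyl-4-(3-methylbut-2-en-1-yl)furan-2(5H)-one | CC(C)=CCC1=C(C)C(=O)O[C@H]1/C=C(C)/CCCO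
F6 | step 12 | (4E)-4-methyl-5-[(2S)-4-methyl-3-(3-methylbut-2-en-1-yl)-5-oxo-2,5-dihydrofuran-2-yl]pent-4-enal | CC(C)=CCC1=C(C)C(=O)O[C@H]1/C=C(C)/CCC=O
F7 | step 12 | methyl (2Z,6E)-6-methyl-7-[(2S)-4-methyl-3-(3-methylbut-2-en-1-yl)-5-oxo-2,5-dihydrofuran-2-yl]-2-(pent-3-yn-1-yl)hepta-2,6-dienoate | CC(C)=CCC1=C(C)C(=O)O[C@H]1/C=C(C)/CC/C=C(/CCC#CC)C(=O)OC
F8 | step 12 | methyl (2Z,6E)-7-{(2S)-3-[(3,3-dimethyloxiran-2-yl)methyl]-4-methyl-5-oxo-2,5-dihydrofuran-2-yl}-6-methyl-2-(pent-3-yn-1-yl)hepta-2,6-dienoate (epoxide centre undefined) | CC1(C)OC1CC2=C(C)C(=O)O[C@H]2/C=C(C)/CC/C=C(/CCC#CC)C(=O)OC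
F9 | step 5 | (2E)-6-{[tert-butyl(dimethyl)silyl]oxy}-3-methylhex-2-enal | O=C/C=C(C)/CCCO[Si](C)(C)C(C)(C)C
A1 | alternative 1 | 17-membered propargyl allyl ether with two orthoesters and the C13 silyl ether (C14 and C17 drawn trans across C1=C15) | O1C/C(C23OCC(C)(CO2)CO3)=C/C[C@H](O[Si](C)(C)C(C)(C)C)/C(C)=C/CC/C(C45OCC(C)(CO4)CO5)=C/CCC#CC1
A2 | alternative 1 | 14-membered propargylic alcohol with a 2-propenyl orthoester branch at C1 (C1 as one epimer) | CC12COC(OC1)(OC2)/C3=C\CCC#C[C@H](O)[C@@H](C(=C)C45OCC(C)(CO4)CO5)C[C@H](O[Si](C)(C)C(C)(C)C)/C(C)=C/CC3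
A3 | alternative 2 | 13-O-triethylsilyl macrocycle (same structure as 25) | COC(=O)/C1=C\CC/C(C)=C/[C@@H]2OC(=O)C(C)=C2C[C@H](O[Si](CC)(CC)CC)/C(C)=C/CC1
A4 | alternative 3 | open-chain diyne with butenolide and C13 silyl ether, both alkynes methyl-capped | COC(=O)/C(CCC#CC)=C\CC/C(C)=C/[C@@H]1OC(=O)C(C)=C1C[C@H](O[Si](C)(C)C(C)(C)C)C#CC
A5 | alternative 3 | 14-membered cycloalkyne with C13 silyl ether | COC(=O)/C1=C\CC/C(C)=C/[C@@H]2OC(=O)C(C)=C2C[C@H](O[Si](C)(C)C(C)(C)C)C#CCC1
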